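The time of reading is 50 s, and what I want at that moment is how the substrate has divided between ring and open dimer.

    substrate + substrate ⇌ open dimer (K1 = 1.2 M⁻¹, k1 = 0.032 M⁻¹ s⁻¹)
    substrate → ring (k2 = 0.035 s⁻¹)

substrate 0.80 M; time 50 s

- a species is counted by the substrate in it: one open dimer counts as two
- a doubled species enters its step squared and goes two at a time
- the reaction counts as stopped when no species that holds the substrate changes by six tenths of a point or more over the second half of the time
- run time (flask): 50 s

- which holds at 50 s: what has brought the reaction to rest, or that it has not come to rest (all of the substrate has reacted / it is still moving / forward and back rates have come level)
- how much of the substrate has reacted by 50 s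
- how much ring there is at 50 s, in percent of the substrate charged

I follow one free substrate molecule, and let a be the fraction of the charge still free. It can close, at 0.035 s⁻¹, or pair, at 0.0512 s⁻¹ times a, counting that each turn takes two. Reopening acts on open dimer, not on a free molecule, so it is no exit from this fork, and these two rates remain. Their ratio is the even fraction, 68.4%, the value of a at which closing and forward pairing are level; the even fraction over a gives the odds for closing, a selectivity factor. At the charge, pairing is faster, and at this first fork a molecule closes with chance 40.6%. Free substrate and open dimer together pass on to ring at no more than 0.035 s⁻¹, so I expect ring below 82.6% at the reading, and I reckon no further.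

The forecast holds that it is still moving, since “ring formation is irreversible”, with 81% reacted (78% to 85%) and 65% ring (60% to 70%).

The simulation gives that it is still moving, with 82.5% reacted and 65.1% ring. In this flask substrate stands at 69.0% after 5.00 s, level with the even fraction, and the odds for closing over forward pairing then grow to 1.6 at 14.7 s and 3.91 at 50.0 s. The same charge read at 12.0 s has substrate at 47.3%, so odds of 1.45, and holds 28.4% ring against 24.3% open dimer.

(The constants are assumed; the flask was simulated.)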